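**Retrosynthetic overview**

1. The last disconnection is the C6–CH2 bond between the chromene and the filicinic ring C. It is made by reductive Knoevenagel alkylation of propionylfilicinic acid (from flopropione by gem-dimethylation) with a chromene-6-carbaldehyde.
2. The strategy rests on ring B, the fully substituted benzene ring of the chromene (numbering O1, C2, C3=C4, C4a, C5 to C8, C8a): oxygen at C5, C7 and C8a alternates with carbon at C4a, C6 and C8.
3. Ring B is built in one step by thermal benzannulation of 3-ethoxy-2-methylcyclobutenone with a prenyl triisopropylsiloxyalkyne, forming C8a–C4a and C5–C6. The cyclobutenone gives C6–Me, C7–OEt, C8–H and, from its carbonyl, C8a–OH; the alkyne gives C4a–prenyl and C5–OSi.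
4. Ring order: ring B first, then pyran ring A by DDQ closure of the prenyl group onto the lone C8a hydroxyl. Afterwards C6–Me is oxidised to CHO, C8–H is acylated by directed metalation, and the ethyl and silyl ethers are removed.
5. Precursors: the cyclobutenone from 1-ethoxypropyne and dichloroketene, then zinc dechlorination; the siloxyalkyne from ethyl 4-methylpent-3-enoate by Kowalski ynolate formation and O-silylation.

Key step: step 4

Remark: the target has no stereocentre and no stereogenic double bond; it is made as the enol tautomer of the given SMILES, and the four starting materials are taken as purchasable.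

**Route**

Step 1
Reactants: 1 1-ethoxyprop-1-yne; 2 trichloroacetyl chloride
Product: 3 4,4-dichloro-3-ethoxy-2-methylcyclobut-2-en-1-one
Conditions: Zn–Cu couple, Et2O/DME, slow addition of 2, 0 °C to rt
Reagents that add atoms: none
Why: Zinc converts 2 into dichloroketene, which undergoes a ketene–ynol ether [2+2] cycloaddition in which the nucleophilic methyl-bearing alkyne carbon bonds to the ketene carbonyl carbon, so the CCl2 group ends next to the ethoxy-bearing carbon.

Step 2
Reactants: 3 4,4-dichloro-3-ethoxy-2-methylcyclobut-2-en-1-one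
Product: 4 3-ethoxy-2-methylcyclobut-2-en-1-one
Conditions: Zn dust, AcOH, TMEDA, EtOH, 0 °C to rt
Reagents that add atoms: none
Why: Zinc/acetic acid reductive dechlorination of the alpha,alpha-dichloroketone, buffered by TMEDA against zinc-salt-induced chloride migration, is the standard second stage of cyclobutenone synthesis from dichloroketene adducts.

Step 3
Reactants: 5 ethyl 4-methylpent-3-enoate
Product: 7 triisopropyl[(5-methylhex-4-en-1-yn-1-yl)oxy]silane, via lithium ynolate 6 (not isolated)
Conditions: CH2Br2, LiTMP (lithium 2,2,6,6-tetramethylpiperidide), THF, −78 °C; LiN(SiMe3)2; s-BuLi, −78 to −20 °C; then i-Pr3SiCl, −78 °C to rt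
Reagents that add atoms: dibromomethane, BrCBr; chlorotriisopropylsilane, CC(C)[Si](Cl)(C(C)C)C(C)C
Why: Kowalski ester homologation, in which LiCHBr2 addition, deprotonation, bromine–lithium exchange and 1,2-shift of the ester substituent give ynolate 6, and the bulky chlorosilane reacts at oxygen to give the ynol silyl ether and not a silylketene.

Step 4
Reactants: 4 3-ethoxy-2-methylcyclobut-2-en-1-one; 7 triisopropyl[(5-methylhex-4-en-1-yn-1-yl)oxy]silane
Product: 12 5-ethoxy-4-methyl-2-(3-methylbut-2-en-1-yl)-3-[(triisopropylsilyl)oxy]phenol, via vinylketene 8 (not isolated), via vinylcyclobutenone 9 (not isolated), via dienylketene 10 (not isolated), via cyclohexadienone 11 (not isolated)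
Conditions: PhMe, 80 °C then 110 °C, sealed tube, slight excess of 7
Reagents that add atoms: none
Why: Heat opens the four-membered ring of 4 in a four-electron electrocyclic step to vinylketene 8, and the prenyl-bearing carbon of ynol silyl ether 7, its nucleophilic terminus, adds to the ketene carbonyl carbon in a [2+2] cycloaddition that gives 2-vinylcyclobutenone 9 with the new C8a–C4a and C5–C6 bonds. A second four-electron opening turns 9 into dienylketene 10, whose thermally allowed disrotatory six-electron electrocyclisation joins C8 to C8a and so closes carbocyclic ring B as dienone 11, which enolises to phenol 12. The closest known reaction is the Danheiser benzannulation of cyclobutenones with trialkylsiloxyalkynes to monosilylated resorcinols; the 3-ethoxy group only adds a third oxygen to the ring. No stereocentre is created. The single selectivity required is the orientation of the ketene–alkyne cycloaddition, and the oxygen-induced polarisation of 7 secures it, so the free hydroxyl (C8a) ends beside the prenyl group (C4a), the silyloxy group sits at C5, and 4 supplies C6–Me, C7–OEt and C8–H.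

Step 5
Reactants: 12 5-ethoxy-4-methyl-2-(3-methylbut-2-en-1-yl)-3-[(triisopropylsilyl)oxy]phenol
Product: 14 7-ethoxy-2,2,6-trimethyl-5-[(triisopropylsilyl)oxy]-2H-chromene, via quinone methide 13 (not isolated)
Conditions: DDQ (1.1 equiv), PhH, rt to 60 °C
Reagents that add atoms: none
Why: DDQ dehydrogenation of an ortho-prenylphenol, in which hydride loss from the benzylic and allylic CH2 gives ortho-quinone methide 13 and its oxa-six-electron electrocyclisation closes pyran ring A on the only free hydroxyl; this doubly activated secondary C–H should react ahead of the para methyl group.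

Step 6
Reactants: 14 7-ethoxy-2,2,6-trimethyl-5-[(triisopropylsilyl)oxy]-2H-chromene
Product: 16 7-ethoxy-2,2-dimethyl-5-[(triisopropylsilyl)oxy]-2H-chromene-6-carbaldehyde, via benzylic alcohol 15 (not isolated)
Conditions: DDQ (2.5 equiv), 1,4-dioxane/H2O (10:1), rt to 50 °C
Reagents that add atoms: water, O
Why: DDQ benzylic oxidation of a para-alkoxytoluene, in which hydride abstraction from the C6 methyl gives a benzyl cation stabilised by the para pyran oxygen and both ortho oxygens, water traps it as 15, and a second equivalent oxidises this electron-rich benzyl alcohol to the aldehyde, which deactivates the ring against further oxidation.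

Step 7
Reactants: 16 7-ethoxy-2,2-dimethyl-5-[(triisopropylsilyl)oxy]-2H-chromene-6-carbaldehyde
Product: 17 6-(dimethoxymethyl)-7-ethoxy-2,2-dimethyl-5-[(triisopropylsilyl)oxy]-2H-chromene
Conditions: HC(OMe)3, PPTS (cat.), MeOH, rt; Et3N quench
Reagents that add atoms: trimethyl orthoformate, COC(OC)OC
Why: Acid-catalysed acetalisation with the orthoformate as water scavenger masks the aldehyde against the organolithium of the next step under conditions too mild to touch the aryl silyl ether or the chromene double bond.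

Step 8
Reactants: 17 6-(dimethoxymethyl)-7-ethoxy-2,2-dimethyl-5-[(triisopropylsilyl)oxy]-2H-chromene
Product: 20 7-ethoxy-2,2-dimethyl-8-propanoyl-5-[(triisopropylsilyl)oxy]-2H-chromene-6-carbaldehyde, via aryllithium 18 (not isolated), via acetal ketone 19 (not isolated)
Conditions: n-BuLi, TMEDA, Et2O, 0 °C; EtC(O)N(OMe)Me, −78 °C to rt; then 1 M HCl, THF, rt
Reagents that add atoms: N-methoxy-N-methylpropanamide, CCC(=O)N(C)OC; water, O
Why: Directed ortho-metalation at the only ring C–H, which lies between the ethoxy group and the pyran oxygen, gives 18, Weinreb amide acylation stops at the ketone stage, and the dilute acid of the work-up hydrolyses the electron-rich benzylic acetal of 19.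

Step 9
Reactants: 20 7-ethoxy-2,2-dimethyl-8-propanoyl-5-[(triisopropylsilyl)oxy]-2H-chromene-6-carbaldehyde
Product: 21 7-hydroxy-2,2-dimethyl-8-propanoyl-5-[(triisopropylsilyl)oxy]-2H-chromene-6-carbaldehyde
Conditions: MgI2·OEt2 (3 equiv), PhMe/Et2O, 80 °C; 1 M HCl work-up
Reagents that add atoms: none
Why: Chelation-assisted ether cleavage, in which MgI2 binds the ethoxy oxygen between its two flanking carbonyl groups and iodide displaces the ethyl group by SN2, a mild method for alkoxy groups ortho to carbonyls that should spare the pyran, the chromene double bond and the silyl ether.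

Step 10
Reactants: 21 7-hydroxy-2,2-dimethyl-8-propanoyl-5-[(triisopropylsilyl)oxy]-2H-chromene-6-carbaldehyde
Product: 22 5,7-dihydroxy-2,2-dimethyl-8-propanoyl-2H-chromene-6-carbaldehyde
Conditions: n-Bu4NF, AcOH, THF, 0 °C
Reagents that add atoms: none
Why: Fluoride-mediated cleavage of the aryl silyl ether, buffered with acetic acid so that the phenoxide of the keto aldehyde is protonated at once.

Step 11
Reactants: 23 flopropione (1-(2,4,6-trihydroxyphenyl)propan-1-one)
Product: 25 propionylfilicinic acid (3,5-dihydroxy-4,4-dimethyl-2-propanoylcyclohexa-2,5-dien-1-one), via methylphloroglucinol 24 (not isolated)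
Conditions: NaOMe (3 equiv), MeI (2.2 equiv), MeOH, 0 °C to rt; then aq. HCl
Reagents that add atoms: iodomethane, CI
Why: Dearomatising C-methylation of the acylphloroglucinol anion, in which the first methyl gives 24 and the second enters the same carbon to give the gem-dimethyl triketone, is the classical preparation of acylfilicinic acids; the product must be separated from isomeric dimethyl compounds.

Step 12
Reactants: 22 5,7-dihydroxy-2,2-dimethyl-8-propanoyl-2H-chromene-6-carbaldehyde; 25 propionylfilicinic acid
Product: 27 2-[(5,7-dihydroxy-2,2-dimethyl-8-propanoyl-2H-chromen-6-yl)methyl]-3,5-dihydroxy-4,4-dimethyl-6-propanoylcyclohexa-2,5-dien-1-one (CNP0277188.0), via alkylidene trione 26 (not isolated)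
Conditions: L-proline (20 mol%), Hantzsch ester (diethyl 2,6-dimethyl-1,4-dihydropyridine-3,5-dicarboxylate, 1.2 equiv), CH2Cl2/EtOH, rt
Reagents that add atoms: none
Why: Organocatalytic reductive Knoevenagel alkylation of a cyclic 1,3-dicarbonyl, in which proline-mediated condensation of 22 at the free ring CH of 25 gives alkylidene trione 26, which should accept hydride from the Hantzsch ester at the benzylic carbon faster than a second molecule of 25 can add, leaving the methylene bridge with no stereocentre.

**Compound list**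

1 | 1-ethoxyprop-1-yne | CCOC#CC | starting material
2 | trichloroacetyl chloride | O=C(Cl)C(Cl)(Cl)Cl | starting material
3 | 4,4-dichloro-3-ethoxy-2-methylcyclobut-2-en-1-one | CCOC1=C(C)C(=O)C1(Cl)Cl | intermediate
4 | 3-ethoxy-2-methylcyclobut-2-en-1-one | CCOC1=C(C)C(=O)C1 | intermediate
5 | ethyl 4-methylpent-3-enoate | CCOC(=O)CC=C(C)C | starting material
6 | lithium 5-methylhex-4-en-1-yn-1-olate | [Li+].[O-]C#CCC=C(C)C | intermediate (not isolated)
7 | triisopropyl[(5-methylhex-4-en-1-yn-1-yl)oxy]silane | CC(C)=CCC#CO[Si](C(C)C)(C(C)C)C(C)C | intermediate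
8 | 3-ethoxy-2-methylbuta-1,3-dien-1-one (vinylketene) | CCOC(=C)C(C)=C=O | intermediate (not isolated)
9 | 4-(1-ethoxyethenyl)-4-methyl-2-(3-methylbut-2-en-1-yl)-3-[(triisopropylsilyl)oxy]cyclobut-2-en-1-one (racemic) | CCOC(=C)C1(C)C(=O)C(CC=C(C)C)=C1O[Si](C(C)C)(C(C)C)C(C)C | intermediate (not isolated)
10 | (3E)-5-ethoxy-4-methyl-2-(3-methylbut-2-en-1-yl)-3-[(triisopropylsilyl)oxy]hexa-1,3,5-trien-1-one (dienylketene) | O=C=C(CC=C(C)C)/C(O[Si](C(C)C)(C(C)C)C(C)C)=C(C)\C(OCC)=C | intermediate (not isolated)
11 | 5-ethoxy-4-methyl-2-(3-methylbut-2-en-1-yl)-3-[(triisopropylsilyl)oxy]cyclohexa-2,4-dien-1-one | CCOC1=C(C)C(O[Si](C(C)C)(C(C)C)C(C)C)=C(CC=C(C)C)C(=O)C1 | intermediate (not isolated)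
12 | 5-ethoxy-4-methyl-2-(3-methylbut-2-en-1-yl)-3-[(triisopropylsilyl)oxy]phenol | CCOc1cc(O)c(CC=C(C)C)c(O[Si](C(C)C)(C(C)C)C(C)C)c1C | intermediate
13 | (6Z)-3-ethoxy-4-methyl-6-(3-methylbut-2-en-1-ylidene)-5-[(triisopropylsilyl)oxy]cyclohexa-2,4-dien-1-one (ortho-quinone methide) | CCOC1=CC(=O)/C(=C\C=C(C)C)C(O[Si](C(C)C)(C(C)C)C(C)C)=C1C | intermediate (not isolated)
14 | 7-ethoxy-2,2,6-trimethyl-5-[(triisopropylsilyl)oxy]-2H-chromene | CCOc1cc2OC(C)(C)C=Cc2c(O[Si](C(C)C)(C(C)C)C(C)C)c1C | intermediate
15 | {7-ethoxy-2,2-dimethyl-5-[(triisopropylsilyl)oxy]-2H-chromen-6-yl}methanol | CCOc1cc2OC(C)(C)C=Cc2c(O[Si](C(C)C)(C(C)C)C(C)C)c1CO | intermediate (not isolated)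
16 | 7-ethoxy-2,2-dimethyl-5-[(triisopropylsilyl)oxy]-2H-chromene-6-carbaldehyde | CCOc1cc2OC(C)(C)C=Cc2c(O[Si](C(C)C)(C(C)C)C(C)C)c1C=O | intermediate
17 | 6-(dimethoxymethyl)-7-ethoxy-2,2-dimethyl-5-[(triisopropylsilyl)oxy]-2H-chromene | CCOc1cc2OC(C)(C)C=Cc2c(O[Si](C(C)C)(C(C)C)C(C)C)c1C(OC)OC | intermediate
18 | {6-(dimethoxymethyl)-7-ethoxy-2,2-dimethyl-5-[(triisopropylsilyl)oxy]-2H-chromen-8-yl}lithium | CCOc1c([Li])c2OC(C)(C)C=Cc2c(O[Si](C(C)C)(C(C)C)C(C)C)c1C(OC)OC | intermediate (not isolated)
19 | 1-{6-(dimethoxymethyl)-7-ethoxy-2,2-dimethyl-5-[(triisopropylsilyl)oxy]-2H-chromen-8-yl}propan-1-one | CCOc1c(C(=O)CC)c2OC(C)(C)C=Cc2c(O[Si](C(C)C)(C(C)C)C(C)C)c1C(OC)OC | intermediate (not isolated)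
20 | 7-ethoxy-2,2-dimethyl-8-propanoyl-5-[(triisopropylsilyl)oxy]-2H-chromene-6-carbaldehyde | CCOc1c(C(=O)CC)c2OC(C)(C)C=Cc2c(O[Si](C(C)C)(C(C)C)C(C)C)c1C=O | intermediate
21 | 7-hydroxy-2,2-dimethyl-8-propanoyl-5-[(triisopropylsilyl)oxy]-2H-chromene-6-carbaldehyde | CCC(=O)c1c(O)c(C=O)c(O[Si](C(C)C)(C(C)C)C(C)C)c2C=CC(C)(C)Oc12 | intermediate
22 | 5,7-dihydroxy-2,2-dimethyl-8-propanoyl-2H-chromene-6-carbaldehyde | CCC(=O)c1c(O)c(C=O)c(O)c2C=CC(C)(C)Oc12 | intermediate
23 | flopropione (1-(2,4,6-trihydroxyphenyl)propan-1-one) | CCC(=O)c1c(O)cc(O)cc1O | starting material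
24 | 1-(2,4,6-trihydroxy-3-methylphenyl)propan-1-one | CCC(=O)c1c(O)cc(O)c(C)c1O | intermediate (not isolated)
25 | propionylfilicinic acid (3,5-dihydroxy-4,4-dimethyl-2-propanoylcyclohexa-2,5-dien-1-one) | CCC(=O)C1=C(O)C(C)(C)C(O)=CC1=O | intermediate
26 | 2-[(5,7-dihydroxy-2,2-dimethyl-8-propanoyl-2H-chromen-6-yl)methylidene]-5-hydroxy-4,4-dimethyl-6-propanoylcyclohex-5-ene-1,3-dione (alkene geometry not defined) | CCC(=O)C1=C(O)C(C)(C)C(=O)C(=Cc2c(O)c3C=CC(C)(C)Oc3c(C(=O)CC)c2O)C1=O | intermediate (not isolated)
27 | 2-[(5,7-dihydroxy-2,2-dimethyl-8-propanoyl-2H-chromen-6-yl)methyl]-3,5-dihydroxy-4,4-dimethyl-6-propanoylcyclohexa-2,5-dien-1-one | CCC(=O)C1=C(O)C(C)(C)C(O)=C(Cc2c(O)c3c(c(C(=O)CC)c2O)OC(C)(C)C=C3)C1=O | target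

**Step count**

Total: 12 steps. Longest linear sequence: 10 steps (1, 2, 4, 5, 6, 7, 8, 9, 10, 12); steps 3 and 11 are side branches.

**Steps most likely to fail**

Step 4. The push–pull cyclobutenone may open to the vinylketene too slowly, so that decay of the siloxyalkyne and acylation of the product phenol by late-formed ketene overtake the annulation. The fallback generates vinylketene 8 at room temperature by photochemical Wolff rearrangement. It sets out from 7 and comes back at 12. 1-Ethoxyvinyllithium (ethyl vinyl ether, t-BuLi, THF) is acylated with N-methoxy-N-methylpropanamide to 2-ethoxypent-1-en-3-one F1. Its lithium enolate (LiN(SiMe3)2, −78 °C) is trifluoroacetylated with CF3CO2CH2CF3 to 5-ethoxy-1,1,1-trifluoro-3-methylhex-5-ene-2,4-dione F2. Detrifluoroacetylative diazo transfer (MsN3, Et3N, H2O, MeCN) gives 2-diazo-4-ethoxypent-4-en-3-one F3. Irradiation of F3 with 7 in CH2Cl2, then warming to 80–110 °C, should lead through 8 to 11 to phenol 12.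

Step 6. Hydride abstraction from the primary C6 methyl may be slower than attack of DDQ on the electron-rich chromene double bond or the free C8 position, so that adducts and oligomers form instead of the aldehyde. The fallback brings the benzylic carbon in at the alcohol oxidation level. It sets out from 7 (with 2 as ketene source) and comes back at 16. Lithium ethoxyacetylide (ethoxyacetylene, n-BuLi, THF, −78 °C) is alkylated with chloromethyl methyl ether to 1-ethoxy-3-methoxyprop-1-yne F4. The conditions of step 1 give 4,4-dichloro-3-ethoxy-2-(methoxymethyl)cyclobut-2-en-1-one F5, and those of step 2 give 3-ethoxy-2-(methoxymethyl)cyclobut-2-en-1-one F6. Benzannulation with 7 as in step 4 should give 5-ethoxy-4-(methoxymethyl)-2-(3-methylbut-2-en-1-yl)-3-[(triisopropylsilyl)oxy]phenol F7. DDQ in benzene closes the pyran to 7-ethoxy-6-(methoxymethyl)-2,2-dimethyl-5-[(triisopropylsilyl)oxy]-2H-chromene F8. DDQ in wet CH2Cl2 then oxidises the electron-rich benzyl methyl ether, the reaction used to cleave dimethoxybenzyl ethers, to aldehyde 16.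

Step 9. Iodide displacement at an ethyl (not methyl) group may be slow, and long exposure to the Lewis acid may ionise the tertiary allylic O1–C2 bond of the pyran beside the C8 ketone. The fallback is an SN2 dealkylation under basic conditions with no Lewis acid: NaSEt in DMF at 100 °C, where the aryloxide flanked by two carbonyl groups is a good leaving group. It sets out from 20 and comes back at 21.

**Further compounds**

F1 | step 4 | 2-ethoxypent-1-en-3-one | C=C(OCC)C(=O)CC
F2 | step 4 | 5-ethoxy-1,1,1-trifluoro-3-methylhex-5-ene-2,4-dione | C=C(OCC)C(=O)C(C)C(=O)C(F)(F)F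
F3 | step 4 | 2-diazo-4-ethoxypent-4-en-3-one | C=C(OCC)C(=O)C(C)=[N+]=[N-]
F4 | step 6 | 1-ethoxy-3-methoxyprop-1-yne | CCOC#CCOC
F5 | step 6 | 4,4-dichloro-3-ethoxy-2-(methoxymethyl)cyclobut-2-en-1-one | CCOC1=C(COC)C(=O)C1(Cl)Cl
F6 | step 6 | 3-ethoxy-2-(methoxymethyl)cyclobut-2-en-1-one | CCOC1=C(COC)C(=O)C1
F7 | step 6 | 5-ethoxy-4-(methoxymethyl)-2-(3-methylbut-2-en-1-yl)-3-[(triisopropylsilyl)oxy]phenol | CCOc1cc(O)c(CC=C(C)C)c(O[Si](C(C)C)(C(C)C)C(C)C)c1COC
F8 | step 6 | 7-ethoxy-6-(methoxymethyl)-2,2-dimethyl-5-[(triisopropylsilyl)oxy]-2H-chromene | CCOc1cc2OC(C)(C)C=Cc2c(O[Si](C(C)C)(C(C)C)C(C)C)c1COC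
F0 | step 9 | none | none
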